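Dissolved substrate is left over at the end of both earlier runs, 37.6% in beta and 22.6% in eta at 8.00 h, beside a target that has stopped rising, so these runs have to be read for the partner, which couples with dissolved substrate to target and also decomposes on its own.

common to all: solid substrate 0.20 M
- beta: partner 0.30 M; protic impurity 0.13 M; run made earlier
- eta: partner 0.30 M; protic impurity 0.30 M; run made earlier
- flask: partner 0.300 M; protic impurity 0.200 M; time 6.0 h

The runs differ in protic impurity, which quenches the solid before it dissolves, and the flask with 0.200 M lies between beta with 0.13 M and eta with 0.30 M.

| run | time / h | target / % | dissolved substrate / % | solid substrate / % |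
|---|---|---|---|---|
| beta | 1.33 | 21.0 | 21.6 | 35.3 |
| beta | 3.00 | 34.7 | 36.6 | 2.2 |
| beta | 4.00 | 35.4 | 39.6 | 0.5 |
| beta | 6.00 | 35.5 | 37.5 | 0 |
| beta | 8.00 | 34.6 | 37.6 | 0 |
| eta | 0.500 | 9.6 | 11.4 | 56.6 |
| eta | 1.00 | 16.1 | 20.0 | 28.7 |
| eta | 2.00 | 29.8 | 27.0 | 1.1 |
| eta | 4.00 | 33.0 | 23.2 | 0 |
| eta | 8.00 | 34.6 | 22.6 | 1.2 |

(standard deviation of a reading: 1 percentage point)

- solid substrate is a solid; its amount is given per volume of the solution
- reactions considered so far: partner -> decomposed reagent; dissolved substrate + partner -> target; solid substrate + protic impurity -> quenched substrate; solid substrate <-> dissolved substrate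
- at the start none of the solid substrate is in solution
- dissolved substrate means what is dissolved; the solid is not counted in it

But target ends at 34.6% in beta and 34.6% in eta, although dissolved substrate ends higher in beta than in eta, so target is better counted against the partner. The partner has two ways out, coupling and decomposition, and both draw on the same charge. That suggests one number, the partner's catch, the part of the charged partner that ends as target, read here as 23.1%. Carried to 0.300 M partner on 0.20 M solid substrate in the flask, this reckoning gives target 34.6%; it says nothing of saturation.

1. the target standing at 6.0 h, as a percentage of the solid substrate charged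
2. concentration of dissolved substrate in solution at 6.0 h, in percent of saturation

The forecast gives 35% and 74%, its ground for target being: “Partner has evidently decomposed by about 4 h”.

The flask gives 35.2% and 60.8%, the second 13 percentage points below the forecast.

    partner → decomposed reagent (k = 0.0140 min⁻¹)
    dissolved substrate + partner → target (k = 0.150 M⁻¹ min⁻¹)
    solid substrate + protic impurity → quenched substrate (k = 0.0400 M⁻¹ min⁻¹)
    solid substrate ⇌ dissolved substrate, rate k4*(cs4 - [dissolved substrate]) while solid is left; crystals form when [dissolved substrate] > cs4 (solubility = 0.100 M, k = 0.0150 min⁻¹)

The partner's half-life by decomposition alone, 0.83 h, is shorter than the 1.05 h by which half of the target-forming turnover is done. At 6.00 h the flask holds 0.037% of its partner beside 30.4% dissolved substrate. Its catch comes to 23.5%, and the earlier catch, carried to the neighbour flask with 0.80 M solid substrate and the same partner, gives 8.66% target, where that flask holds 8.90%.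

(Readings and results were computed on assumed constants; scatter was added.)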